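**Retrosynthetic overview**

- 33 ⇐ 32 (C1 equilibration) ⇐ 31 (desilylation) ⇐ 28 + 29 (hydroboration and B-alkyl Suzuki coupling attach the butenolide) ⇐ 24 (aldol and dehydration put a vinyl arm on C9, anti to the C8 methyl).
- 24 ⇐ 23 ⇐ 21: one intramolecular (4+3) cycloaddition forms C1–C5 and C8–C9 and closes the cyclopentane (C1–C2–C3–C4–C5) and the cycloheptenone (C10, C9, C8, C7, C6, C5, C1) together; no ring exists before step 12.
- Feature used: ketone C10 with its α-carbons C9 and C1 is an oxyallyl unit; C5(O)=C6–C7=C8(Me) is a 1-oxygenated diene whose oxygen-bearing end C5 is the ring-fusion carbon; C2–C3–C4 is a three-atom tether from C1 to C5 that carries the C3 stereocentre and the quaternary C4.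
- 21 ⇐ Grignard reagent of bromide 17 + Weinreb amide 19 (C1–C10 bond; the regiodefined chloro ketone is made last); 17 ⇐ (S)-pantolactone 1 (C2–C5 with C3–O), methylenation (C1) and butenyl addition (C6–C8 plus methyl).

Key step: step 12

Remark: target numbering (C1–C10 as above) is used for all intermediates; TBS = tert-butyldimethylsilyl, TBSO = its ether.
Assumption: the trans ring fusion of the target (H1 anti to the C5 oxygen) is taken to be the thermodynamically preferred C1 configuration of the free β-hydroxy ketone.

**Route**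

Step 1
Reactants: 1 (S)-pantolactone
Product: 2 (3S)-3-(TBSO)-4,4-dimethyloxolan-2-one
Conditions: TBSCl, imidazole, DMF, rt
Reagents that add atoms: tert-butyldimethylsilyl chloride, CC(C)(C)[Si](C)(C)Cl
Why: Imidazole-promoted silylation protects the secondary hydroxyl that becomes C3–O, and the stereocentre is not involved.

Step 2
Reactants: 2 (3S)-3-(TBSO)-4,4-dimethyloxolan-2-one
Product: 3 (3S)-3-(TBSO)-4,4-dimethyloxolan-2-ol (anomer mixture)
Conditions: iBu2AlH, CH2Cl2, −78 °C; Rochelle salt work-up
Reagents that add atoms: none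
Why: Partial reduction of the lactone stops at the lactol because the aluminium hemiacetal is stable at −78 °C.

Step 3
Reactants: 3 lactol; 4 methyltriphenylphosphonium bromide
Product: 7 (3R)-3-(TBSO)-2,2-dimethylpent-4-en-1-ol, via methylenetriphenylphosphorane 5 (not isolated), via open-chain hydroxy aldehyde 6 (not isolated)
Conditions: nBuLi, THF, 0 °C; then 3, 0 °C → rt
Reagents that add atoms: none
Why: Wittig methylenation of the hydroxy aldehyde tautomer of the lactol supplies C1, the lithium counter-ion and low temperature should limit 1,5-silyl migration, and the C3 stereocentre is untouched.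

Step 4
Reactants: 7 (3R)-3-(TBSO)-2,2-dimethylpent-4-en-1-ol
Product: 8 (3R)-3-(TBSO)-2,2-dimethylpent-4-enal
Conditions: Dess–Martin periodinane, CH2Cl2, rt
Reagents that add atoms: none
Why: Dess–Martin oxidation of the neopentyl alcohol gives the C5 aldehyde, which has no α-hydrogen and cannot epimerise.

Step 5
Reactants: 8 aldehyde; 9 but-1-yne
Product: 12 (3R,6E)-3-(TBSO)-4,4-dimethylnona-1,6-dien-5-ol (C5 epimers), via (E)-but-1-enylzirconocene chloride 10 (not isolated), via (E)-but-1-enyl(methyl)zinc 11 (not isolated)
Conditions: Cp2Zr(H)Cl, CH2Cl2, rt; Me2Zn, −65 °C; then 8, 0 °C; aq. NH4Cl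
Reagents that add atoms: none
Why: Syn-hydrozirconation of the alkyne fixes the E geometry, zirconium-to-zinc transmetalation gives an alkenylzinc that adds 1,2 to the hindered aldehyde, and the new carbinol centre is formed as a mixture that is oxidised away in step 8.

Step 6
Reactants: 12 dienol
Product: 14 (3R,6E)-3-(TBSO)-4,4-dimethylnon-6-ene-1,5-diol (C5 epimers), via B-alkyl-9-BBN adduct 13 (not isolated)
Conditions: 9-BBN (excess), THF, rt; then NaOH, H2O2, 0 °C
Reagents that add atoms: hydrogen peroxide, OO
Why: Hydroboration–oxidation with 9-BBN takes the monosubstituted terminal alkene far faster than the internal E-alkene and places the oxygen on C1 (anti-Markovnikov).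

Step 7
Reactants: 14 diol
Product: 15 (3E,7R)-9-bromo-7-(TBSO)-6,6-dimethylnon-3-en-5-ol (C5 epimers)
Conditions: CBr4, PPh3, CH2Cl2, −20 → 0 °C
Reagents that add atoms: carbon tetrabromide, BrC(Br)(Br)Br
Why: Appel bromination should select the unhindered primary alcohol over the secondary allylic alcohol, which is flanked by the quaternary C4.

Step 8
Reactants: 15 bromo alcohol
Product: 16 (3E,7R)-9-bromo-7-(TBSO)-6,6-dimethylnon-3-en-5-one
Conditions: Dess–Martin periodinane, CH2Cl2, rt
Reagents that add atoms: none
Why: Dess–Martin oxidation of the allylic alcohol gives the E-enone and removes the provisional C5 carbinol centre.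

Step 9
Reactants: 16 bromo enone
Product: 17 (2E,4Z,7R)-9-bromo-5,7-bis(TBSO)-6,6-dimethylnona-2,4-diene
Conditions: TBSOTf, Et3N, CH2Cl2, −78 → 0 °C
Reagents that add atoms: tert-butyldimethylsilyl trifluoromethanesulfonate, CC(C)(C)[Si](C)(C)OS(=O)(=O)C(F)(F)F
Why: O-silylation of the s-cis enone and γ-deprotonation (soft vinylogous enolisation, the only mode open because C4 has no hydrogen) give the silyl dienol ether with the bulky C4 trans to C7 on C5=C6 (Z) and the E geometry at the new C7=C8 bond, without a free dienolate that could displace the bromide.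

Step 10
Reactants: 18 (S)-2-chloropropanoyl chloride
Product: 19 (S)-2-chloro-N-methoxy-N-methylpropanamide
Conditions: MeNH(OMe)·HCl, pyridine, CH2Cl2, 0 °C
Reagents that add atoms: N,O-dimethylhydroxylamine hydrochloride, CNOC.Cl
Why: Acylation of the amine by the acid chloride gives the Weinreb amide, and any loss of configuration at the chlorinated carbon is of no consequence because that centre is erased in step 12.

Step 11
Reactants: 17 bromo dienol ether; 19 Weinreb amide
Product: 21 (2S,6R,8Z,10E)-2-chloro-6,8-bis(TBSO)-7,7-dimethyldodeca-8,10-dien-3-one, via Grignard reagent 20 (not isolated)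
Conditions: Mg, THF, rt → 40 °C; then 19, −20 → 0 °C; aq. NH4Cl
Reagents that add atoms: none
Why: Weinreb ketone synthesis: the primary Grignard reagent adds to the amide carbonyl faster than it touches the α-chloride and the chelated tetrahedral intermediate prevents over-addition, so the chloro ketone is formed regiodefined at C9 with the dienol ether already in place.

Step 12
Reactants: 21 chloro ketone
Product: 23 cis-fused 7,9-bis(TBSO)-3,4,8,8-tetramethylbicyclo[5.3.0]dec-5-en-2-one (target numbering: H1 cis to C5–O; C8 methyl trans to C5–O; C9 methyl cis to C8 methyl), via oxyallyl cation 22 (not isolated)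
Conditions: Et3N, LiClO4 (3 M in Et2O), rt, high dilution
Reagents that add atoms: none
Why: Triethylamine enolises the chloro ketone towards C1 and lithium-assisted loss of chloride releases the oxyallyl cation 22, which adds across the two ends of the s-cis silyloxydiene in a single asynchronous (4+3) cycloaddition in which C9–C8 bonding leads because C8 is the nucleophilic end of the dienol ether; the closest known reaction type is the base-induced intramolecular oxyallyl (4+3) cycloaddition of α-chloro ketones with three-atom-tethered dienes and furans. The cyclopentane closes through the C1–C5 bond in a 5-exo sense (the diene stays outside the tether ring), and the cycloheptenone is the (4+3) ring itself, completed by the C8–C9 bond. C8 and C5 are fixed relative to each other by the diene geometry, since suprafacial addition puts the outside C8 methyl and the inside C5 silyloxy group on opposite faces, and their absolute sense comes from the C3 stereocentre, whose silyloxy group should sit pseudo-equatorial in the chair-like tether, anti to the C5 silyloxy group. C1 and C9 follow from the compact transition state of the W-shaped oxyallyl (cis ring fusion, C9 methyl cis to C8 methyl) and are provisional, because C9 is later made quaternary through its enolate and C1 is equilibrated. The step needs (4+3) periselectivity over (3+2) closure at C7 and over alkylation at C6, and it needs the correct diene face; these rest on the short tether that holds C1 over C5, on the quaternary C4 that shields C6, and on the aprotic, weakly Lewis acidic medium.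

Step 13
Reactants: 23 cycloadduct
Product: 24 cis-fused 7,9-bis(TBSO)-3,4,8,8-tetramethylbicyclo[5.3.0]decan-2-one
Conditions: H2 (1 atm), Pt/C, EtOAc, rt
Reagents that add atoms: none
Why: Heterogeneous hydrogenation saturates the cis-disubstituted C6=C7 bond without creating a stereocentre, platinum being preferred to palladium to avoid hydrogenolysis of the allylic tertiary silyl ether.

Step 14
Reactants: 24 ketone; 25 acetaldehyde
Product: 27 C9-(1-hydroxyethyl) ketone (carbinol epimers; C9 methyl cis to C8 methyl), via lithium enolate 26 (not isolated)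
Conditions: LiN(iPr)2, THF, −78 °C; then 25, −78 °C; AcOH quench at −78 °C
Reagents that add atoms: none
Why: Kinetic deprotonation should remove the more accessible C9–H (C1–H is shielded by the adjacent quaternary C5 and its silyloxy group), and aldol addition of enolate 26 on the face anti to the pseudo-axial C8 methyl sets the C9 quaternary centre with its methyl cis to the C8 methyl.

Step 15
Reactants: 27 aldol
Product: 28 C9-vinyl ketone (3-ethenyl-7,9-bis(TBSO)-3,4,8,8-tetramethylbicyclo[5.3.0]decan-2-one)
Conditions: Burgess reagent, toluene, 70 °C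
Reagents that add atoms: none
Why: Burgess dehydration by syn-elimination of the sulfamate can only run towards the methyl group because C9 carries no hydrogen, and the neighbouring acyl group disfavours ionisation and skeletal shift.

Step 16
Reactants: 28 vinyl ketone; 29 4-bromofuran-2(5H)-one
Product: 31 cis-fused bis-silyl ether of the C1 epimer of the target, via B-alkyl-9-BBN adduct 30 (not isolated)
Conditions: 9-BBN, THF, rt → 50 °C; then 29, PdCl2(dppf), K3PO4 (3 M aq.), DMF, rt
Reagents that add atoms: none
Why: 9-BBN hydroborates the vinyl group at its terminus while the hindered C10 ketone is left alone, and B-alkyl Suzuki–Miyaura coupling of borane 30 with the vinylogous acyl bromide 29 forms the bond from the two-carbon arm to C4 of the butenolide.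

Step 17
Reactants: 31 bis-silyl ether
Product: 32 C1 epimer of the target (cis-fused diol)
Conditions: HF (48% aq.), MeCN, rt → 40 °C
Reagents that add atoms: none
Why: Acidic fluoride cleaves the secondary C3 and tertiary C5 silyl ethers without the basic conditions that would open the β-hydroxy ketone by retro-aldol cleavage or isomerise the butenolide.

Step 18
Reactants: 32 cis-fused diol
Product: 33 target CNP0077405.2
Conditions: DBU (cat.), toluene, rt
Reagents that add atoms: none
Why: Amidine-catalysed enolisation at C1, the only enolisable position next to C10, should equilibrate the ring fusion to the trans isomer, in which the C5 hydroxyl and the C10 carbonyl are syn and hydrogen-bonded, while the non-polar medium and catalytic base keep the alkoxide concentration too low for retro-aldol cleavage.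

**Compound list**

1 | (S)-pantolactone | O[C@@H]1C(=O)OCC1(C)C | starting material
2 | (3S)-3-(TBSO)-4,4-dimethyloxolan-2-one | CC(C)(C)[Si](C)(C)O[C@@H]1C(=O)OCC1(C)C | intermediate
3 | (3S)-3-(TBSO)-4,4-dimethyloxolan-2-ol, anomer mixture | CC(C)(C)[Si](C)(C)O[C@@H]1C(O)OCC1(C)C | intermediate
4 | methyltriphenylphosphonium bromide | C[P+](c1ccccc1)(c1ccccc1)c1ccccc1.[Br-] | starting material
5 | methylenetriphenylphosphorane | C=P(c1ccccc1)(c1ccccc1)c1ccccc1 | intermediate
6 | (2S)-2-(TBSO)-4-hydroxy-3,3-dimethylbutanal | CC(C)(C)[Si](C)(C)O[C@H](C=O)C(C)(C)CO | intermediate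
7 | (3R)-3-(TBSO)-2,2-dimethylpent-4-en-1-ol | C=C[C@@H](O[Si](C)(C)C(C)(C)C)C(C)(C)CO | intermediate
8 | (3R)-3-(TBSO)-2,2-dimethylpent-4-enal | C=C[C@@H](O[Si](C)(C)C(C)(C)C)C(C)(C)C=O | intermediate
9 | but-1-yne | CCC#C | starting material
10 | (E)-but-1-enylzirconocene chloride | CC/C=C/[Zr+2]Cl.c1cc[cH-]c1.c1cc[cH-]c1 | intermediate
11 | (E)-but-1-enyl(methyl)zinc | CC/C=C/[Zn]C | intermediate
12 | (3R,6E)-3-(TBSO)-4,4-dimethylnona-1,6-dien-5-ol, C5 epimers | C=C[C@@H](O[Si](C)(C)C(C)(C)C)C(C)(C)C(O)/C=C/CC | intermediate
13 | B-alkyl-9-BBN adduct of 12 (boron on C1) | C1CCC2CCCC1B2CC[C@@H](O[Si](C)(C)C(C)(C)C)C(C)(C)C(O)/C=C/CC | intermediate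
14 | (3R,6E)-3-(TBSO)-4,4-dimethylnon-6-ene-1,5-diol, C5 epimers | OCC[C@@H](O[Si](C)(C)C(C)(C)C)C(C)(C)C(O)/C=C/CC | intermediate
15 | (3E,7R)-9-bromo-7-(TBSO)-6,6-dimethylnon-3-en-5-ol, C5 epimers | BrCC[C@@H](O[Si](C)(C)C(C)(C)C)C(C)(C)C(O)/C=C/CC | intermediate
16 | (3E,7R)-9-bromo-7-(TBSO)-6,6-dimethylnon-3-en-5-one | BrCC[C@@H](O[Si](C)(C)C(C)(C)C)C(C)(C)C(=O)/C=C/CC | intermediate
17 | (2E,4Z,7R)-9-bromo-5,7-bis(TBSO)-6,6-dimethylnona-2,4-diene | BrCC[C@@H](O[Si](C)(C)C(C)(C)C)C(C)(C)/C(O[Si](C)(C)C(C)(C)C)=C/C=C/C | intermediate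
18 | (S)-2-chloropropanoyl chloride | C[C@H](Cl)C(Cl)=O | starting material
19 | (S)-2-chloro-N-methoxy-N-methylpropanamide | C[C@H](Cl)C(=O)N(C)OC | intermediate
20 | Grignard reagent of 17 (magnesium on C1) | Br[Mg]CC[C@@H](O[Si](C)(C)C(C)(C)C)C(C)(C)/C(O[Si](C)(C)C(C)(C)C)=C/C=C/C | intermediate
21 | (2S,6R,8Z,10E)-2-chloro-6,8-bis(TBSO)-7,7-dimethyldodeca-8,10-dien-3-one (key-step precursor) | C[C@H](Cl)C(=O)CC[C@@H](O[Si](C)(C)C(C)(C)C)C(C)(C)/C(O[Si](C)(C)C(C)(C)C)=C/C=C/C | intermediate
22 | oxyallyl cation C9–C10(O)–C1, drawn as zwitterion | C[CH+]C([O-])=CC[C@@H](O[Si](C)(C)C(C)(C)C)C(C)(C)/C(O[Si](C)(C)C(C)(C)C)=C/C=C/C | intermediate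
23 | cis-fused 7,9-bis(TBSO)-3,4,8,8-tetramethylbicyclo[5.3.0]dec-5-en-2-one (key-step product) | C[C@@H]1C=C[C@@]2(O[Si](C)(C)C(C)(C)C)[C@H](C[C@@H](O[Si](C)(C)C(C)(C)C)C2(C)C)C(=O)[C@@H]1C | intermediate
24 | cis-fused 7,9-bis(TBSO)-3,4,8,8-tetramethylbicyclo[5.3.0]decan-2-one | C[C@@H]1CC[C@@]2(O[Si](C)(C)C(C)(C)C)[C@H](C[C@@H](O[Si](C)(C)C(C)(C)C)C2(C)C)C(=O)[C@@H]1C | intermediate
25 | acetaldehyde | CC=O | starting material
26 | lithium enolate of 24 (C9=C10) | C[C@@H]1CC[C@@]2(O[Si](C)(C)C(C)(C)C)[C@H](C[C@@H](O[Si](C)(C)C(C)(C)C)C2(C)C)C(O[Li])=C1C | intermediate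
27 | C9-(1-hydroxyethyl) ketone, carbinol epimers | C[C@@H]1CC[C@@]2(O[Si](C)(C)C(C)(C)C)[C@H](C[C@@H](O[Si](C)(C)C(C)(C)C)C2(C)C)C(=O)[C@@]1(C)C(C)O | intermediate
28 | C9-vinyl ketone | C[C@@H]1CC[C@@]2(O[Si](C)(C)C(C)(C)C)[C@H](C[C@@H](O[Si](C)(C)C(C)(C)C)C2(C)C)C(=O)[C@@]1(C)C=C | intermediate
29 | 4-bromofuran-2(5H)-one | O=C1C=C(Br)CO1 | starting material
30 | B-alkyl-9-BBN adduct of 28 | C[C@@H]1CC[C@@]2(O[Si](C)(C)C(C)(C)C)[C@H](C[C@@H](O[Si](C)(C)C(C)(C)C)C2(C)C)C(=O)[C@@]1(C)CCB1C2CCCC1CCC2 | intermediate
31 | cis-fused bis-TBS ether of the C1 epimer of the target | C[C@@H]1CC[C@@]2(O[Si](C)(C)C(C)(C)C)[C@H](C[C@@H](O[Si](C)(C)C(C)(C)C)C2(C)C)C(=O)[C@@]1(C)CCC1=CC(=O)OC1 | intermediate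
32 | C1 epimer of the target (cis-fused diol) | C[C@@H]1CC[C@@]2(O)[C@H](C[C@@H](O)C2(C)C)C(=O)[C@@]1(C)CCC1=CC(=O)OC1 | intermediate
33 | CNP0077405.2 | C[C@@H]1CC[C@@]2(O)[C@@H](C[C@@H](O)C2(C)C)C(=O)[C@@]1(C)CCC1=CC(=O)OC1 | target

**Step count and risks**

Total step count: 18. Longest linear sequence: 17 steps (1 to 33 through steps 1–9 and 11–18; step 10 is a one-step side branch).

Steps most likely to fail:

1. Step 12. The cation may be captured stepwise by the dienol ether: C1 may bond to the nucleophilic C6, or the C9–C8 bonded intermediate may close onto C7 to a cyclopentanone. The Z-configured open-chain diene, which must reach the s-cis form with its silyloxy group inside, may also react so slowly that Favorskii-type decomposition of the chloro ketone takes over. The fallback sets out from 21 and comes back at 23. It changes the reactive species from a base-generated lithium oxyallyl to a silver-generated silyloxyallyl cation, the variant with the best record for open-chain dienes. The chloro ketone is enolised kinetically on the CH2 side (LiN(SiMe3)2, Me3SiCl, THF, −78 °C) to the isolable 2-(trimethylsilyloxy)allyl chloride F1. The cation is then released without base by AgClO4 in nitromethane/CH2Cl2 at −40 °C, and loss of the trimethylsilyl group on work-up should give ketone 23.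

2. Step 14. Deprotonation may occur on the C1 side, followed by β-elimination of the C5 silanolate, and the aldehyde may add from the face syn to the C8 methyl. The fallback sets out from 24 and comes back at 27. The ketone is converted without strong base (Me3SiOTf, Et3N, CH2Cl2, 0 °C) into the C9 trimethylsilyl enol ether F2. Its regiochemistry can be checked at this stage; a C1-side isomer cannot eliminate and can be separated and hydrolysed back to 24. A Mukaiyama aldol addition of F2 to acetaldehyde (BF3·OEt2, CH2Cl2, −78 °C) then forms the C9 quaternary centre under Lewis acid control.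

3. Step 18. The equilibration may stall at a mixture of ring-fusion isomers, or the free β-hydroxy ketone may open by retro-aldol cleavage of the C1–C5 bond or dehydrate. The fallback sets out from 28 and comes back at 33. It replaces thermodynamic by kinetic control while the C5 oxygen is still silylated. Ketone 28 is deprotonated at its only α-hydrogen with in situ trapping (KN(SiMe3)2, Me3SiCl, THF, −78 °C) to the C1 trimethylsilyl enol ether F3. Protonolysis with Bu4NF/AcOH at −78 °C should deliver the proton anti to the adjacent C5 silyloxy group and give the trans-fused vinyl ketone F4. Hydroboration with 9-BBN to the borane F5 and Suzuki–Miyaura coupling with 29 (as in step 16) give the trans-fused bis-silyl butenolide F6, and aqueous HF in MeCN (as in step 17) releases 33 directly.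

**Further compounds**

F1 | step 12 | 2-(trimethylsilyloxy)allyl chloride from 21 (C1=C10 enol silane) | C[C@H](Cl)C(O[Si](C)(C)C)=CC[C@@H](O[Si](C)(C)C(C)(C)C)C(C)(C)/C(O[Si](C)(C)C(C)(C)C)=C/C=C/C
F2 | step 14 | C9 trimethylsilyl enol ether of 24 | C[C@@H]1CC[C@@]2(O[Si](C)(C)C(C)(C)C)[C@H](C[C@@H](O[Si](C)(C)C(C)(C)C)C2(C)C)C(O[Si](C)(C)C)=C1C
F3 | step 18 | C1 trimethylsilyl enol ether of 28 | C[C@@H]1CC[C@@]2(O[Si](C)(C)C(C)(C)C)C(C[C@@H](O[Si](C)(C)C(C)(C)C)C2(C)C)=C(O[Si](C)(C)C)[C@@]1(C)C=C
F4 | step 18 | trans-fused C9-vinyl ketone (C1 epimer of 28) | C[C@@H]1CC[C@@]2(O[Si](C)(C)C(C)(C)C)[C@@H](C[C@@H](O[Si](C)(C)C(C)(C)C)C2(C)C)C(=O)[C@@]1(C)C=C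
F5 | step 18 | B-alkyl-9-BBN adduct of F4 | C[C@@H]1CC[C@@]2(O[Si](C)(C)C(C)(C)C)[C@@H](C[C@@H](O[Si](C)(C)C(C)(C)C)C2(C)C)C(=O)[C@@]1(C)CCB1C2CCCC1CCC2
F6 | step 18 | trans-fused bis-TBS ether of the target | C[C@@H]1CC[C@@]2(O[Si](C)(C)C(C)(C)C)[C@@H](C[C@@H](O[Si](C)(C)C(C)(C)C)C2(C)C)C(=O)[C@@]1(C)CCC1=CC(=O)OC1
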